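Count what is left. In a closed flask, whatever has not become side product A is still substrate or stands in target, isomer of the product or side product B, so I reckon with two fractions of the charge, taking no substrate as left at the last reading.

| setting | east | south-west | Sunday's | Saturday's | Monday's |
|---|---|---|---|---|---|
| substrate | 0.0067 M | 0.015 M | 0.010 M | 0.010 M | 0.010 M |
| coupling partner | 8 mM | 8 mM | 8.00 mM | 8.00 mM | 8.00 mM |
| rival reagent | 0.0105 M | 0.0105 M | 0.0105 M | 0.0105 M | 0.0105 M |
| temperature | −5 °C | 8 °C | 0 °C |  | 15 °C |
| remark | run made earlier | run made earlier |  | at 15 °C until 40 min, from then on at 0 °C |  |
| time |  |  | 80 min | 80 min | 80 min |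

- east (time / min: target / %, side product A / %): 12.0: 19.9, 59.2; 25.0: 19.3, 64.8; 40.0: 18.5, 68.2; 50.0: 17.3, 66.7
- south-west (time / min: target / %, side product A / %): 6.00: 18.7, 50.2; 15.0: 22.6, 51.9; 30.0: 24.8, 53.1; 50.0: 25.5, 51.1

(scatter of a reading: 0.5 percentage points)

- the best flask by share of target in all that became target or side product A or isomer of the product or side product B; "all alike" if 1.5 percentage points covers them all (Sunday's / Saturday's / Monday's / all alike)
- share of target in all that became target or side product A or isomer of the product or side product B, Sunday's
- share of target in all that became target or side product A or isomer of the product or side product B, Saturday's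
- share of target in all that became target or side product A or isomer of the product or side product B, Monday's

- percentages count the substrate that a species holds: one side product B counts as two

The first fraction is the escape, one minus the fraction in side product A. The second is the keep, the target divided by the escape, a selectivity within what escaped. I get the keep in two ways, from the last reading of each earlier run:

east: escape 33 percentage points, keep 0.520
south-west: escape 49 points, keep 0.521

These are different flasks and the two keeps agree, so I carry their mean, 0.520, and the asked share is then keep times escape.

The escape of a new flask also has two ways, a straight line in temperature and one in substrate charge: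

Sunday's: by temperature 0.393, by charge 0.395
Monday's: by temperature 0.573, by charge 0.395

They agree for Sunday's and part for Monday's. The two runs changed charge and temperature together, so the temperature line may book the larger charge as warmth, and for Monday's it runs on to 15 °C, warmer than the 8 °C of the south-west run; I take it to be the line that cheats. But the charge line is blind to warmth, so I commit to the middle, 0.484.

The readings of side product A in the south-west run stand flat within their scatter from 15.0 min, so I expect it finished in the warm part of Saturday's, which then shares Monday's escape. My reckoning gives 0.204 for Sunday's and 0.252 for both Saturday's and Monday's.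

The forecast differs: 21%, 25.5% and 24% for Sunday's, Saturday's and Monday's, with Saturday's best, since “cooling protects the target”.

The flasks give 21.0% for Sunday's, 24.1% for Saturday's and 29.3% for Monday's, so Monday's is best.

    rival reagent → decomposed reagent (k = 6.40 × 10⁻⁴ s⁻¹, Ea = 92.0 kJ mol⁻¹)
    target ⇌ isomer of the product (K = 0.540, k = 0.00180 s⁻¹, Ea = 87.0 kJ mol⁻¹, ΔH = −31.0 kJ mol⁻¹)
    substrate + target → side product B (k = 0.0480 M⁻¹ s⁻¹, Ea = 39.0 kJ mol⁻¹)
    substrate + coupling partner → target (k = 0.190 M⁻¹ s⁻¹, Ea = 42.0 kJ mol⁻¹)
    substrate + rival reagent → side product A (k = 0.430 M⁻¹ s⁻¹, Ea = 52.0 kJ mol⁻¹)
    (constants at 0 °C)

Monday's shows an escape of 43 points and a keep of 0.687 against my 0.520, while Saturday's has a like escape but a lower keep, 0.565, near the 0.579 of Sunday's, which ends at the same temperature. In Sunday's, half of the turnover up to the asked time of the step from substrate and coupling partner to target is done by 3.36 min, earlier than for the step from rival reagent to decomposed reagent, at 10.9 min.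

Readings and results stem from a simulated flask for substances that don't exist; scatter was added.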